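**Assumption:** the SMILES is read literally, i.e. a trans-fused hydroazulene, (1R,5S,6R,7S,9R,11S,12S) in the locants used below. Locants: C1/C5 ring-fusion carbons; C2–C4 the other five-ring carbons (C4 bears CH3); C6 carbinol carbon; C7 carries the side chain; C8 CH2; C9 ring CH–OAc; C10 C(=CH2); C11 side-chain CH(CH3); C12 side-chain CH(OAc).

## Retrosynthetic overview

1. Target ⇐ C6 ketone (last step, bulky hydride) ⇐ C9 alcohol of opposite configuration (Mitsunobu inversion installs the C9 acetate) ⇐ SmI2 opening of the C5–O bond of an oxygen-bridged tricycle.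
2. Key step: one rhodium-catalysed cascade converts an acyclic 2-diazo-1,3-diketone aldehyde with a terminal allene into that tricycle. The cyclic carbonyl ylide (oxygen ring) forms first; ring A (cyclopentanone, C1–C5 bond) and ring B (seven-membered carbocycle, C9–C10 bond) then form together by intramolecular (3+2) addition to the allene, which also supplies the exocyclic methylene.
3. The ring A carbonyl becomes C3=C4–CH3 by enol triflate formation and methyl cross-coupling after the cascade.
4. Cascade substrate ⇐ crossed Claisen condensation of hepta-5,6-dien-2-one with a cis-β-methyl-γ-prenyl butyrolactone alkylated anti at C7, then diazo transfer.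
5. Lactone ⇐ syn-crotylboration of 4-methylpent-3-enal (sets C11 and C12), hydroboration, oxidative lactonisation.

## Route

Step 1
Reactants: 1 4-methylpent-3-en-1-ol
Product: 2 4-methylpent-3-enal
Conditions: Dess–Martin periodinane, pyridine, CH2Cl2, 0 °C; used at once as a solution
Reagents that add atoms: none
Why: Dess–Martin oxidation stops at the aldehyde and, buffered with pyridine, is mild enough not to move the β,γ-double bond into conjugation.

Step 2
Reactants: 2 4-methylpent-3-enal; 3 (Z)-crotylboronic acid pinacol ester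
Product: 4 (3S,4S)-3,7-dimethylocta-1,6-dien-4-ol
Conditions: (R)-3,3'-bis(2,4,6-triisopropylphenyl)-1,1'-binaphthyl-2,2'-diyl hydrogen phosphate (5 mol %), 4 Å MS, toluene, −30 °C; aqueous work-up
Reagents that add atoms: none
Why: Chiral-phosphoric-acid-catalysed crotylboration, in which the closed chair (Zimmerman–Traxler) transition state turns the Z-boronate into the syn CH3/OH relationship and the (R)-acid is expected to direct attack to the Re face of the aldehyde (the mirror-image acid would give ent-4), setting C11 (S) and C12 (S).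

Step 3
Reactants: 4 (3S,4S)-3,7-dimethylocta-1,6-dien-4-ol
Product: 6 (3S,4S)-3,7-dimethyloct-6-ene-1,4-diol, via B-alkyl-9-borabicyclo[3.3.1]nonane 5 (not isolated)
Conditions: 9-BBN, THF, 0 °C to rt; then NaOH, H2O2, 0 °C
Reagents that add atoms: hydrogen peroxide, OO
Why: Hydroboration–oxidation, in which 9-BBN adds anti-Markovnikov to the monosubstituted alkene far faster than to the trisubstituted prenyl alkene and the C–B bond is oxidised with retention, leaving both stereocentres untouched.

Step 4
Reactants: 6 (3S,4S)-3,7-dimethyloct-6-ene-1,4-diol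
Product: 8 (4S,5S)-4-methyl-5-(3-methylbut-2-en-1-yl)oxolan-2-one (cis-lactone), via lactol 7 (not isolated)
Conditions: 2,2,6,6-tetramethylpiperidin-1-oxyl (10 mol %), PhI(OAc)2 (2.5 equiv), CH2Cl2, rt
Reagents that add atoms: none
Why: Oxoammonium oxidation is selective for the primary alcohol, the aldehyde is trapped by the C12 hydroxyl as lactol 7 and this is oxidised on to the γ-lactone (oxidative lactonisation of a 1,4-diol).

Step 5
Reactants: 8 cis-lactone; 9 tert-butyl(2-iodoethoxy)dimethylsilane
Product: 11 (3S,4S,5S)-3-[2-(tert-butyldimethylsilyloxy)ethyl]-4-methyl-5-(3-methylbut-2-en-1-yl)oxolan-2-one, via lithium enolate 10 (not isolated)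
Conditions: LiN(i-Pr)2, THF, −78 °C; then 9, DMPU, −78 to −20 °C
Reagents that add atoms: none
Why: Lactone enolate alkylation (SN2), in which the electrophile enters on the face anti to the cis-disposed C11 methyl and C12 prenyl groups and so sets C7 (S) trans to both.

Step 6
Reactants: 12 hex-5-yn-2-one
Product: 14 hepta-5,6-dien-2-one, via propargylic amine 13 (not isolated)
Conditions: (CH2O)n, CuBr (0.5 equiv), i-Pr2NH, 1,4-dioxane, reflux
Reagents that add atoms: formaldehyde (as paraformaldehyde), C=O
Why: Crabbé allene homologation, in which copper-catalysed Mannich coupling gives propargylic amine 13 and a copper-assisted 1,5-hydride shift with loss of the imine gives the terminal allene.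

Step 7
Reactants: 11 silyloxyethyl lactone; 14 hepta-5,6-dien-2-one (2.3 equiv)
Product: 16 (9S,10S,11S)-9-[2-(tert-butyldimethylsilyloxy)ethyl]-11-hydroxy-10,14-dimethylpentadeca-1,2,13-triene-6,8-dione, via lithium enolate 15 (not isolated)
Conditions: 14, LiN(i-Pr)2 (2.3 equiv), THF, −78 °C; then 11, −78 to 0 °C; AcOH quench
Reagents that add atoms: none
Why: Crossed Claisen condensation, in which the kinetic methyl-side enolate 15 attacks the lactone carbonyl (C6) and ring opening is driven by deprotonation of the new 1,3-diketone by the second equivalent of enolate, the less basic ketone enolate leaving C7 unenolised.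

Step 8
Reactants: 16 hydroxy 1,3-diketone
Product: 18 (9S,10S,11S)-9-[2-(tert-butyldimethylsilyloxy)ethyl]-7-diazo-10,14-dimethyl-6,8-dioxopentadeca-1,2,13-trien-11-yl acetate, via hydroxy diazo diketone 17 (not isolated)
Conditions: 4-acetamidobenzenesulfonyl azide, Et3N, MeCN, 0 °C to rt; then Ac2O, 4-(dimethylamino)pyridine (10 mol %), rt
Reagents that add atoms: 4-acetamidobenzenesulfonyl azide, CC(=O)Nc1ccc(cc1)S(=O)(=O)N=[N+]=[N-]; acetic anhydride, CC(=O)OC(C)=O
Why: Regitz diazo transfer to the 1,3-diketone, followed in the same flask by acetylation of the C12 hydroxyl, which is clean because the diazo diketone has no enolisable C5–H left to be O-acylated.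

Step 9
Reactants: 18 diazo diketone silyl ether
Product: 19 (9S,10S,11S)-7-diazo-9-(2-hydroxyethyl)-10,14-dimethyl-6,8-dioxopentadeca-1,2,13-trien-11-yl acetate
Conditions: HF·pyridine, pyridine, THF, 0 °C to rt
Reagents that add atoms: none
Why: Fluoride-driven desilylation of the primary silyl ether, to which the acceptor-stabilised diazo group, the acetate and the allene are inert.

Step 10
Reactants: 19 primary alcohol
Product: 20 (9S,10S,11S)-7-diazo-10,14-dimethyl-6,8-dioxo-9-(2-oxoethyl)pentadeca-1,2,13-trien-11-yl acetate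
Conditions: Dess–Martin periodinane, pyridine, CH2Cl2, 0 °C to rt
Reagents that add atoms: none
Why: Dess–Martin oxidation gives the γ-keto aldehyde under near-neutral conditions that neither epimerise C7 nor touch the diazo diketone.

Step 11
Reactants: 20 diazo diketone aldehyde
Product: 22 oxygen-bridged tricyclic diketone (5,9-epoxy bridge, C4 and C6 ketones, C10 methylidene, C7 side chain (2S,3S)-3-acetoxy-6-methylhept-5-en-2-yl; 1S,5R,7S,9S; H-1 anti to the oxygen bridge), via carbonyl ylide 21 (not isolated)
Conditions: Rh2(OAc)4 (2 mol %), benzene, 80 °C, slow addition of 20 (0.005 M)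
Reagents that add atoms: none
Why: Proposed new method: the rhodium carbenoid from the 2-diazo-1,3-diketone is captured by the aldehyde oxygen through a six-membered ring to give carbonyl ylide 21, which adds across the proximal allene π bond held three atoms away (C5–C1 and C9–C10 bonds), so the oxygen ring, the cyclopentanone and the seven-membered carbocycle form in one operation with the methylidene already on C10; the C7 side chain takes the exo (equatorial) position of the emerging 8-oxabicyclo[3.2.1]octanone rather than sitting under the new two-carbon bridge, which fixes C1, C5 and C9 relative to C7, and the closest known reaction is the Padwa tandem carbonyl-ylide formation–intramolecular (3+2) cycloaddition with tethered alkenes.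

Step 12
Reactants: 22 tricyclic diketone
Product: 24 C4 enol triflate (C3=C4–OTf; 1S,5R,7S,9S), via potassium enolate 23 (not isolated)
Conditions: KN(SiMe3)2 (1.05 equiv), THF, −78 °C; then PhNTf2, −78 to −40 °C
Reagents that add atoms: N-phenylbis(trifluoromethanesulfonimide), O=S(=O)(N(c1ccccc1)S(=O)(=O)C(F)(F)F)C(F)(F)F
Why: Kinetic deprotonation by the bulky amide takes the unhindered C3 methylene of the cyclopentanone (C5 is quaternary and the C7 methine beside the other ketone is shielded by the branched side chain), and O-sulfonylation fixes the C3=C4 position (enol triflate formation).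

Step 13
Reactants: 24 enol triflate
Product: 25 bridged methylcyclopentene ketone (C3=C4–CH3; 1S,5R,7S,9S)
Conditions: Me2Zn, Pd(PPh3)4 (5 mol %), THF, 0 °C to rt
Reagents that add atoms: dimethylzinc, C[Zn]C
Why: Negishi cross-coupling, in which zerovalent palladium inserts into the alkenyl triflate, methyl is transferred from zinc and reductive elimination installs the C4 methyl without moving the double bond, Me2Zn being unreactive toward the ketone and the acetate.

Step 14
Reactants: 25 bridged ketone
Product: 26 (1R,5S,7S,9S)-9-hydroxy-6-oxo trans-fused hydroazulene (C3=C4–CH3, C10 methylidene, C12 acetate)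
Conditions: SmI2 (2.2 equiv), THF–MeOH (20:1), −78 °C; neutral work-up
Reagents that add atoms: none
Why: SmI2 reductive cleavage of an α-alkoxy ketone breaks the C5–O bond (α to the C6 ketone and allylic) and leaves the oxygen on C9, and the samarium dienolate is protonated at C5 (α, kinetic) by methanol bound to the samarium alkoxide on O9, which sits on the face the oxygen just left, so hydrogen replaces oxygen with retention to give the trans ring fusion (5S), expected also to be the more stable epimer.

Step 15
Reactants: 26 hydroxy ketone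
Product: 27 (1R,5S,7S,9R)-9-acetoxy-6-oxo trans-fused hydroazulene (C12 acetate retained)
Conditions: PPh3, DIAD, AcOH, THF, 0 °C to rt
Reagents that add atoms: acetic acid, CC(=O)O
Why: Mitsunobu esterification, in which acetate displaces the allylic alkoxyphosphonium by SN2 and so inverts C9 (S to R) while installing the acetate, C6 still being a ketone.

Step 16
Reactants: 27 diacetoxy ketone
Product: 28 (1R,5S,6R,7S,9R)-9-acetoxy-7-[(2S,3S)-3-acetoxy-6-methylhept-5-en-2-yl]-4-methyl-10-methylidene-bicyclo[5.3.0]dec-3-en-6-ol, locants as defined above (CNP0151479.2)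
Conditions: LiBH(s-Bu)3, THF, −78 °C; H2O quench
Reagents that add atoms: none
Why: The bulky borohydride attacks the cycloheptanone from the equatorial direction, anti to the C7 side chain, giving the axial C6 alcohol (6R, cis to the side chain) at a temperature at which both acetates survive.

## Compound list

1 | 4-methylpent-3-en-1-ol | CC(C)=CCCO | starting material
2 | 4-methylpent-3-enal | CC(C)=CCC=O | intermediate
3 | (Z)-crotylboronic acid pinacol ester | C/C=C\CB1OC(C)(C)C(C)(C)O1 | starting material
4 | (3S,4S)-3,7-dimethylocta-1,6-dien-4-ol | C=C[C@H](C)[C@H](CC=C(C)C)O | intermediate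
5 | 9-[(3S,4S)-4-hydroxy-3,7-dimethyloct-6-en-1-yl]-9-borabicyclo[3.3.1]nonane | B1(CC[C@H](C)[C@H](CC=C(C)C)O)C2CCCC1CCC2 | intermediate
6 | (3S,4S)-3,7-dimethyloct-6-ene-1,4-diol | OCC[C@H](C)[C@H](CC=C(C)C)O | intermediate
7 | (4S,5S)-4-methyl-5-(3-methylbut-2-en-1-yl)oxolan-2-ol (lactol, both anomers) | OC1C[C@H](C)[C@H](CC=C(C)C)O1 | intermediate
8 | (4S,5S)-4-methyl-5-(3-methylbut-2-en-1-yl)oxolan-2-one | O=C1C[C@H](C)[C@H](CC=C(C)C)O1 | intermediate
9 | tert-butyl(2-iodoethoxy)dimethylsilane | CC(C)(C)[Si](C)(C)OCCI | starting material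
10 | lithium enolate of lactone 8 | [Li]OC1=C[C@H](C)[C@H](CC=C(C)C)O1 | intermediate
11 | (3S,4S,5S)-3-[2-(tert-butyldimethylsilyloxy)ethyl]-4-methyl-5-(3-methylbut-2-en-1-yl)oxolan-2-one | O=C1[C@@H](CCO[Si](C)(C)C(C)(C)C)[C@H](C)[C@H](CC=C(C)C)O1 | intermediate
12 | hex-5-yn-2-one | CC(=O)CCC#C | starting material
13 | 7-(diisopropylamino)hept-5-yn-2-one | CC(=O)CCC#CCN(C(C)C)C(C)C | intermediate
14 | hepta-5,6-dien-2-one | CC(=O)CCC=C=C | intermediate
15 | lithium hepta-1,5,6-trien-2-olate (kinetic enolate of 14) | [Li]OC(=C)CCC=C=C | intermediate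
16 | (9S,10S,11S)-9-[2-(tert-butyldimethylsilyloxy)ethyl]-11-hydroxy-10,14-dimethylpentadeca-1,2,13-triene-6,8-dione | C=C=CCCC(=O)CC(=O)[C@@H](CCO[Si](C)(C)C(C)(C)C)[C@H](C)[C@H](CC=C(C)C)O | intermediate
17 | (9S,10S,11S)-9-[2-(tert-butyldimethylsilyloxy)ethyl]-7-diazo-11-hydroxy-10,14-dimethylpentadeca-1,2,13-triene-6,8-dione | C=C=CCCC(=O)C(=[N+]=[N-])C(=O)[C@@H](CCO[Si](C)(C)C(C)(C)C)[C@H](C)[C@H](CC=C(C)C)O | intermediate
18 | (9S,10S,11S)-9-[2-(tert-butyldimethylsilyloxy)ethyl]-7-diazo-10,14-dimethyl-6,8-dioxopentadeca-1,2,13-trien-11-yl acetate | C=C=CCCC(=O)C(=[N+]=[N-])C(=O)[C@@H](CCO[Si](C)(C)C(C)(C)C)[C@H](C)[C@H](CC=C(C)C)OC(C)=O | intermediate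
19 | (9S,10S,11S)-7-diazo-9-(2-hydroxyethyl)-10,14-dimethyl-6,8-dioxopentadeca-1,2,13-trien-11-yl acetate | C=C=CCCC(=O)C(=[N+]=[N-])C(=O)[C@@H](CCO)[C@H](C)[C@H](CC=C(C)C)OC(C)=O | intermediate
20 | (9S,10S,11S)-7-diazo-10,14-dimethyl-6,8-dioxo-9-(2-oxoethyl)pentadeca-1,2,13-trien-11-yl acetate | C=C=CCCC(=O)C(=[N+]=[N-])C(=O)[C@@H](CC=O)[C@H](C)[C@H](CC=C(C)C)OC(C)=O | intermediate
21 | six-membered cyclic carbonyl ylide (C5 carbanion, O+=C9H; C5 carries the hexa-4,5-dienoyl group, C7 the side chain) | C=C=CCCC(=O)[C-]1[O+]=CC[C@@H]([C@H](C)[C@H](CC=C(C)C)OC(C)=O)C1=O | intermediate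
22 | oxygen-bridged tricyclic diketone (5,9-epoxy, 4,6-dioxo, 10-methylidene; 1S,5R,7S,9S) | C=C1[C@@H]2C[C@@H]([C@H](C)[C@H](CC=C(C)C)OC(C)=O)C(=O)[C@]3(O2)C(=O)CC[C@@H]13 | intermediate
23 | potassium C3=C4 enolate of 22 | C=C1[C@@H]2C[C@@H]([C@H](C)[C@H](CC=C(C)C)OC(C)=O)C(=O)[C@]3(O2)C(O[K])=CC[C@@H]13 | intermediate
24 | C4 enol triflate of 22 (C3=C4–OTf; 1S,5R,7S,9S) | C=C1[C@@H]2C[C@@H]([C@H](C)[C@H](CC=C(C)C)OC(C)=O)C(=O)[C@]3(O2)C(OS(=O)(=O)C(F)(F)F)=CC[C@@H]13 | intermediate
25 | bridged methylcyclopentene ketone (5,9-epoxy, 6-oxo, C3=C4–CH3; 1S,5R,7S,9S) | C=C1[C@@H]2C[C@@H]([C@H](C)[C@H](CC=C(C)C)OC(C)=O)C(=O)[C@]3(O2)C(C)=CC[C@@H]13 | intermediate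
26 | (1R,5S,7S,9S)-9-hydroxy-6-oxo trans-fused hydroazulene with C12 acetate | C=C1[C@@H](O)C[C@@H]([C@H](C)[C@H](CC=C(C)C)OC(C)=O)C(=O)[C@@H]2C(C)=CC[C@@H]12 | intermediate
27 | (1R,5S,7S,9R)-9-acetoxy-6-oxo trans-fused hydroazulene with C12 acetate | C=C1[C@H](OC(C)=O)C[C@@H]([C@H](C)[C@H](CC=C(C)C)OC(C)=O)C(=O)[C@@H]2C(C)=CC[C@@H]12 | intermediate
28 | CNP0151479.2, (1R,5S,6R,7S,9R,11S,12S) | C=C1[C@H](OC(C)=O)C[C@@H]([C@H](C)[C@H](CC=C(C)C)OC(C)=O)[C@@H](O)[C@@H]2C(C)=CC[C@@H]12 | target

## Step count

Total steps: 16. Longest linear sequence: 15 (steps 1–5 and 7–16); step 6 is a one-step side branch.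

## Three steps most likely to fail

**Step 11 (carbonyl-ylide cascade).** The rhodium carbenoid may cyclopropanate the allene or insert before the aldehyde oxygen captures it. The fallback reaches the same ylide without any metal carbenoid; it sets out from 16 and returns at 22.
- The C12 hydroxyl of 16 is acetylated (Ac2O, pyridine; brief NH3/MeOH treatment to cleave any enol acetate) to give the acetoxy diketone silyl ether F1.
- HF·pyridine frees the primary alcohol F2.
- Dess–Martin oxidation gives the keto aldehyde F3, which is not isolated; piperidinium acetate closes it by intramolecular Knoevenagel condensation (C5 onto C9) to the 2-acylcyclopent-2-enone F4.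
- Nucleophilic epoxidation (t-BuOOH, 1,8-diazabicyclo[5.4.0]undec-7-ene) gives the epoxy diketone F5; either epoxide face serves.
- Heating F5 (toluene, 150 °C, sealed tube) or irradiating it at 300 nm breaks the C5–C9 bond of the diacyl epoxide and gives ylide 21, which closes onto the allene to 22.

**Step 14 (bridge opening, C5 configuration).** External protonation of the samarium dienolate from the open face would give the cis ring fusion, and the β,γ-unsaturated ketone is sensitive to base. The fallback replaces kinetic protonation by thermodynamic control in a separate operation; it sets out from 25 and returns at 26. The cis-fused C5 epimer of 26 F6 is isolated and equilibrated through its dienamine (pyrrolidine 20 mol %, AcOH 20 mol %, CH2Cl2, rt), which reprotonates at C5 under near-neutral conditions and should funnel the material to the trans-fused ketone 26.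

**Step 7 (Claisen acylation by a hindered lactone).** Attack at the α-branched lactone carbonyl may be slow or reversible, and the regiochemistry of the ketone enolate is not perfect. The fallback changes the acyl donor; it sets out from 11 and returns at 16. Lactone 11 is opened with Me(MeO)NH·HCl and AlMe3 (CH2Cl2, 0 °C) to the hydroxy Weinreb amide F7. F7, with one extra equivalent of base for the hydroxyl, is acylated by enolate 15 (THF, −78 to 0 °C) through the stable chelated tetrahedral intermediate and gives 16 on work-up.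

## Further compounds

F1 | step 11 | (9S,10S,11S)-9-[2-(tert-butyldimethylsilyloxy)ethyl]-10,14-dimethyl-6,8-dioxopentadeca-1,2,13-trien-11-yl acetate | C=C=CCCC(=O)CC(=O)[C@@H](CCO[Si](C)(C)C(C)(C)C)[C@H](C)[C@H](CC=C(C)C)OC(C)=O
F2 | step 11 | (9S,10S,11S)-9-(2-hydroxyethyl)-10,14-dimethyl-6,8-dioxopentadeca-1,2,13-trien-11-yl acetate | C=C=CCCC(=O)CC(=O)[C@@H](CCO)[C@H](C)[C@H](CC=C(C)C)OC(C)=O
F3 | step 11 | (9S,10S,11S)-10,14-dimethyl-6,8-dioxo-9-(2-oxoethyl)pentadeca-1,2,13-trien-11-yl acetate | C=C=CCCC(=O)CC(=O)[C@@H](CC=O)[C@H](C)[C@H](CC=C(C)C)OC(C)=O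
F4 | step 11 | 2-(hexa-4,5-dienoyl)cyclopent-2-en-1-one carrying the (2S,3S)-3-acetoxy-6-methylhept-5-en-2-yl side chain at the ring carbon next to the ketone (C7, S) | C=C=CCCC(=O)C1=CC[C@@H]([C@H](C)[C@H](CC=C(C)C)OC(C)=O)C1=O
F5 | step 11 | 2,3-epoxide of F4 (epoxide configuration free) | C=C=CCCC(=O)C12OC1C[C@@H]([C@H](C)[C@H](CC=C(C)C)OC(C)=O)C2=O
F6 | step 14 | cis-fused C5 epimer of 26 (1R,5R,7S,9S) | C=C1[C@@H](O)C[C@@H]([C@H](C)[C@H](CC=C(C)C)OC(C)=O)C(=O)[C@H]2C(C)=CC[C@@H]12
F7 | step 7 | (2S,3S,4S)-2-[2-(tert-butyldimethylsilyloxy)ethyl]-4-hydroxy-N-methoxy-N,3,7-trimethyloct-6-enamide | CON(C)C(=O)[C@@H](CCO[Si](C)(C)C(C)(C)C)[C@H](C)[C@H](CC=C(C)C)O
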